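## Analysis of the target

The target 20 is an isoflavone: a chromen-4-one (ring A fused to the pyranone ring C) that carries ring B at C3. Ring A has the phloroglucinol pattern, with free hydroxyls at C5 and C7 and the third oxygen as O1. Ring B is 1',3',4',5'-tetrasubstituted, with OH at C3', OMe at C4' and a 3-methylbut-2-enyl (prenyl) group at C5'. There is no stereocenter, and the prenyl alkene carries two identical methyl groups, so no configuration has to be set. The sensitive groups are the prenyl alkene (protonation followed by addition or cyclisation onto a neighbouring oxygen, and hydrogenation), C2 of the chromone (ring opening by hard nucleophiles under strong base) and the three phenols. The difficulty sits in ring B: one methyl ether lies between a free phenol and the prenyl group, so three phenols must be told apart from one methyl ether, and C5' is meta to the 3'-OH, so the prenyl group cannot come from a Claisen rearrangement or ortho-alkylation of that phenol. The strategy rests on ring A: C4a is ortho to O1, and in a 3,5-dioxygenated phenoxy group the two carbons ortho to O1 (future C4a and C8) are equivalent, each activated by one ortho and one para oxygen. The C4–C4a bond can therefore be formed last, from a carboxyl group tethered through O1–C2=C3, with no regiochemical question.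

## Retrosynthetic reasoning

**C5'–CH2 (prenyl).** The first cut is the bond between C5' and the benzylic carbon of the prenyl group: 20 goes back to its triacetate 19, and 19 to the aryl bromide 17 and the allylic boronate 18. The prenyl alkene tolerates neither the anhydride-driven ring closure nor the Lewis acid that frees the phenols, so it has to arrive after both. A bromine at C5' is inert to everything before that point and is already present in 1, ortho to the oxygen that becomes the methoxy oxygen. The forward reaction must join the aryl carbon to the unsubstituted end of the allyl unit.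

**O-protecting groups.** 17 is the triacetate of the triol 16, and 16 comes from the tris(isopropyl) ether 15 by dealkylation. The acetates keep phenoxides away from the palladium step. Isopropyl ethers were chosen for the three future hydroxyls because they survive the basic steps, the protic-acid step and the ring closure, yet are cleaved by a boron Lewis acid much faster than the methyl ether at C4'. The forward reaction has to make exactly that distinction.

**C4–C4a (ring C).** In 15 the bond C4–C4a is cut, which leads to the acid 13, activated in the flask as the mixed anhydride 14. The cut is made here because the ring carbon that must be acylated is one of two equivalent, doubly activated positions of a symmetrical phenoxy group, so ring A can enter as a simple symmetrical phenol. Closure of ring C at C2 instead, from a deoxybenzoin, is held in reserve. The forward reaction must acylate ortho to O1 without cleaving the enol ether or the isopropyl ethers.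

**O1–C2 (aryl vinyl ether).** 13 comes from its methyl ester 12, and 12 is cut at O1–C2 into the enol tosylate 9 and the phenol 11. Cutting C3–C1' instead would need a metalated ring B that still carries the bromine reserved for the prenyl group. The forward reaction is an addition–elimination at the β-carbon of the acrylate and needs O-attack rather than C-attack of the phenoxide.

**C2–C3.** 9 is the sulfonate of the enol 8, and 8 is cut at C2–C3 into the arylacetate 6 and the formate 7. Only 6 can form an enolate, so the crossed ester condensation has one possible outcome.

**C3–C4.** 6 is cut between the benzylic carbon and the carboxyl carbon, leading through the ketene dithioacetal S-oxide 5 to the aldehyde 4. Keeping ring B as a benzaldehyde up to this point is deliberate, because the formyl group is what differentiates the two ring-B oxygens in the next disconnection.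

**Ring B oxygens.** 4 goes back to the phenol 3, the catechol 2 and finally 1. In 1 the methyl group is on the wrong oxygen; it is removed and put back on the 4-oxygen, which is the more acidic one (para to the formyl group, ortho to bromine), and the other oxygen then takes the isopropyl group.

**Ring A phenol.** 11 comes from 10 by alkylation of two of its three equivalent hydroxyls.

## Alternatives that were turned down

**Alternative 1:** Ring A is built rather than bought.
- Disconnection: ring A is opened at C4a–C5 to a 3,5,7-triketo ester, masked as the 2-pyranone A2. A2 would come from 4-hydroxy-6-methylpyran-2-one A1 by acylation of its methyl group with a ring-B arylacetic ester.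
- Forward key step: a magnesium alkoxide opens A2, and the carbanion at the future C4a attacks the ester carbonyl in a Claisen-type closure to give the deoxybenzoin A3. Ring C would then be closed by one-carbon insertion at C2.
- For it: it is biomimetic, ring A needs no protection, the prenyl group is carried from the start (no late palladium step), and conversion of a deoxybenzoin into an isoflavone is better precedented than the closure chosen here.
- Against it: ring A is the commercial phenol 10, and A3 is in principle one C-acylation away from 10, so building the ring spends steps on nothing. The dianion of A1 would also be quenched by the acidic benzylic protons of the arylacetic ester. The triketo ester can close by aldol as well as by Claisen condensation. The ring-B problem (oxygen pattern, prenyl group) is untouched.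
- Comparison: it is stronger on protecting-group economy and on avoiding Lewis-acid deprotection. The chosen strategy offers instead a purchased ring A, a regiochemically trivial closure and an aryl bromide that keeps the acid-labile prenyl group out of every acidic step.

**Alternative 2:** Ring B is made as a cyclohexenone and aromatised late.
- Disconnection: ring B is cut at C4'–C5' and C1'–C2' into 1-methoxypropan-2-one A4 and the unsaturated α-keto ester A5.
- Forward key step: the enamine of A4 with a cyclic secondary amine adds through its methoxy-bearing carbon to the β-carbon of A5, and the methyl group then condenses with the keto carbonyl to give the racemic trans cyclohexenone A6. Dehydrogenation would give the benzoate A7.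
- For it: all four substituents of ring B are placed by bond construction, independent of aromatic substitution rules. No selective O-methylation and no palladium step are needed.
- Against it: the enamine of A4 can form on either side. A5 is also a heterodiene that can take the enamine in a hetero-Diels–Alder reaction instead of the Michael/aldol sequence. The two stereocenters of A6 are made only to be destroyed. Aromatisation needs an oxidant in the presence of the prenyl alkene. A7 is a benzoate that still needs phenol protection and a one-carbon homologation before it can be joined to ring A.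
- Comparison: it equals the chosen route in regiochemical certainty for ring B but is far longer. The chosen route gets the same pattern from 1 by three simple oxygen manipulations.

**Alternative 3:** Ring B is made by a furan Diels–Alder reaction.
- Disconnection: ring B is cut at C2'–C3' and C1'–C6' into 3-methoxy-4-(3-methylbut-2-enyl)furan A8 and methyl prop-2-ynoate A9.
- Forward key step: the cycloaddition gives an oxanorbornadiene, which opens under mild acid (the methoxy group directs cleavage of the remote C–O bond) and aromatises to the benzoate A10.
- For it: OH, OMe, prenyl and the carbon substituent are set in one step. The OH/OMe distinction comes for free because the bridging oxygen becomes the phenol. On this point it is stronger than the chosen route, which needs a demethylation/remethylation detour.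
- Against it: A8 is not a commercial compound; it is a labile 3-alkoxyfuran whose own synthesis takes several steps. The ring opening exposes the prenyl alkene to acid. A10 is again a benzoate, several steps (protection, reduction, halide, cyanide, solvolysis) away from the arylacetic unit an isoflavone needs.
- Comparison: the elegance is spent on ring B, which is the easier ring to buy. The chosen strategy puts its one demanding step on the formation of ring C and uses a cheap aromatic for ring B.

Key step: step 11

Assumption: 9, 12, 13 and 14 are drawn as Z isomers (oxygen substituent cis to the carboxyl carbon), the geometry that can close. The route does not depend on geometric purity, because the acylium stage of step 11 is expected to interconvert the isomers.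

## Route

Step 1
Reactants: 1 5-bromovanillin (3-bromo-4-hydroxy-5-methoxybenzaldehyde)
Product: 2 3-bromo-4,5-dihydroxybenzaldehyde
Conditions: AlCl3, pyridine, CH2Cl2, reflux; then aq. HCl
Reagents that add atoms: none
Why: Chelation-assisted O-demethylation: aluminium binds the ortho hydroxy/methoxy pair and pyridine removes the methyl group by SN2 attack; aldehyde and aryl bromide are not affected.

Step 2
Reactants: 2 3-bromo-4,5-dihydroxybenzaldehyde
Product: 3 3-bromo-5-hydroxy-4-methoxybenzaldehyde
Conditions: MeI (1.1 equiv), Li2CO3, DMF, 40 °C
Reagents that add atoms: iodomethane, CI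
Why: Regioselective Williamson etherification: the weak base ionises only the 4-OH (para to CHO, ortho to Br), so that oxygen is methylated and the 5-OH stays free; any doubly methylated material is neutral and is removed by base extraction.

Step 3
Reactants: 3 3-bromo-5-hydroxy-4-methoxybenzaldehyde
Product: 4 3-bromo-4-methoxy-5-(propan-2-yloxy)benzaldehyde
Conditions: 2-bromopropane, K2CO3, DMF, 60 °C
Reagents that add atoms: 2-bromopropane, CC(C)Br
Why: Williamson etherification of the remaining phenol; the isopropyl ether should survive every step up to step 12 and is then cleaved without loss of the methyl ether.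

Step 4
Reactants: 4 3-bromo-4-methoxy-5-(propan-2-yloxy)benzaldehyde
Product: 5 1-bromo-2-methoxy-5-[2-(methylsulfanyl)-2-(methylsulfinyl)ethenyl]-3-(propan-2-yloxy)benzene (racemic at sulfur, alkene geometry not controlled; both are erased in step 5)
Conditions: MeS(O)CH2SMe, Triton B (cat.), THF, reflux
Reagents that add atoms: methyl (methylsulfanyl)methyl sulfoxide, CSCS(C)=O
Why: Knoevenagel-type condensation: the carbanion flanked by sulfide and sulfoxide adds to the non-enolisable aldehyde and water is lost; this is the first half of the known two-step conversion of aromatic aldehydes into arylacetic esters.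

Step 5
Reactants: 5 1-bromo-2-methoxy-5-[2-(methylsulfanyl)-2-(methylsulfinyl)ethenyl]-3-(propan-2-yloxy)benzene
Product: 6 methyl 2-[3-bromo-4-methoxy-5-(propan-2-yloxy)phenyl]acetate
Conditions: HCl (anhydrous), MeOH, 0 °C to rt
Reagents that add atoms: methanol, CO
Why: Acid-catalysed alcoholysis of the ketene dithioacetal S-oxide: protonation at the benzylic carbon, addition of methanol to the sulfur-stabilised cation and a Pummerer-type exchange between the two sulfur atoms release the methyl ester, the sulfoxide oxygen becoming the carbonyl oxygen; aryl isopropyl ethers are stable to HCl in methanol at room temperature.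

Step 6
Reactants: 6 methyl 2-[3-bromo-4-methoxy-5-(propan-2-yloxy)phenyl]acetate; 7 methyl formate
Product: 8 methyl (Z)-2-[3-bromo-4-methoxy-5-(propan-2-yloxy)phenyl]-3-hydroxyprop-2-enoate (chelated enol form of the α-formyl ester)
Conditions: NaH, THF, 0 °C to rt; then cold aq. HCl
Reagents that add atoms: none
Why: Crossed Claisen condensation (α-formylation): only 6 can be enolised, and deprotonation of the acidic product drives the equilibrium; the formyl carbon is the future C2.

Step 7
Reactants: 8 methyl (Z)-2-[3-bromo-4-methoxy-5-(propan-2-yloxy)phenyl]-3-hydroxyprop-2-enoate
Product: 9 methyl (Z)-2-[3-bromo-4-methoxy-5-(propan-2-yloxy)phenyl]-3-{[(4-methylphenyl)sulfonyl]oxy}prop-2-enoate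
Conditions: TsCl, N-methylimidazole, LiOH, THF, 0 °C
Reagents that add atoms: 4-methylbenzenesulfonyl chloride, Cc1ccc(S(=O)(=O)Cl)cc1
Why: O-Sulfonylation of the lithium enolate by the N-sulfonylimidazolium formed from TsCl and N-methylimidazole; chelation of lithium between enolate and ester oxygens is expected to favour the Z sulfonate, though either geometry would serve.

Step 8
Reactants: 10 phloroglucinol (benzene-1,3,5-triol)
Product: 11 3,5-di(propan-2-yloxy)phenol
Conditions: 2-bromopropane (2 equiv), K2CO3, DMF, 50 °C
Reagents that add atoms: 2-bromopropane, CC(C)Br
Why: Twofold Williamson etherification with the halide as limiting reagent; the three hydroxyls are equivalent, so mono-, bis- and tris-ethers are all expected, the bis-ether 11 being separated by chromatography and the mono-ether recycled; carbonate in a polar aprotic solvent favours O- over C-alkylation.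

Step 9
Reactants: 9 methyl (Z)-2-[3-bromo-4-methoxy-5-(propan-2-yloxy)phenyl]-3-{[(4-methylphenyl)sulfonyl]oxy}prop-2-enoate; 11 3,5-di(propan-2-yloxy)phenol
Product: 12 methyl (Z)-2-[3-bromo-4-methoxy-5-(propan-2-yloxy)phenyl]-3-[3,5-di(propan-2-yloxy)phenoxy]prop-2-enoate
Conditions: Cs2CO3, MeCN, rt
Reagents that add atoms: none
Why: Nucleophilic vinylic substitution by addition–elimination: the phenoxide adds to the β-carbon of the acrylate and the ester- and aryl-stabilised carbanion expels tosylate, normally with retention; displacement of β-sulfonyloxy and β-halo acrylates by phenoxides is a known reaction class, and this step forms O1–C2.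

Step 10
Reactants: 12 methyl (Z)-2-[3-bromo-4-methoxy-5-(propan-2-yloxy)phenyl]-3-[3,5-di(propan-2-yloxy)phenoxy]prop-2-enoate
Product: 13 (Z)-2-[3-bromo-4-methoxy-5-(propan-2-yloxy)phenyl]-3-[3,5-di(propan-2-yloxy)phenoxy]prop-2-enoic acid
Conditions: LiOH, THF/MeOH/H2O, 40 °C; then cold aq. HCl to pH 3
Reagents that add atoms: lithium hydroxide, [Li+].[OH-]
Why: Saponification; 3-aryloxyacrylic esters are routinely hydrolysed with hydroxide because donation from the ether oxygen makes the oxygen-bearing alkene carbon a poor acceptor, and cold acidification protects the enol ether.

Step 11
Reactants: 13 (Z)-2-[3-bromo-4-methoxy-5-(propan-2-yloxy)phenyl]-3-[3,5-di(propan-2-yloxy)phenoxy]prop-2-enoic acid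
Product: 15 3-[3-bromo-4-methoxy-5-(propan-2-yloxy)phenyl]-5,7-di(propan-2-yloxy)chromen-4-one, via mixed trifluoroacetic anhydride 14 (not isolated)
Conditions: TFAA (2 equiv), CH2Cl2, 0 °C to rt
Reagents that add atoms: none
Why: This is an intramolecular Friedel–Crafts acylation: TFAA converts the acid into the mixed anhydride 14, which ionises towards an acylium ion whose charge is shared with the aryloxy oxygen through the C2=C3 bond. The ring carbon ortho to the ether oxygen attacks the acyl carbon, and loss of a proton from the arenium ion restores ring A, so C4–C4a is formed and ring C is closed as a six-membered ring (6-exo-trig at the anhydride carbonyl, the nucleophilic carbon being held in reach by the O1–C2=C3 tether). The closest known reaction is the acid-mediated cyclodehydration of 3-aryloxyacrylic acids to chromones, from which this substrate differs only by the aryl group at the future C3. No stereocenter is formed. The step needs acylation ortho to O1, which the tether enforces, and the two ortho carbons are equivalent by the local symmetry of the 3,5-dialkoxyphenoxy group, so only one chromone can result. Each of these carbons is activated by one ortho and one para isopropoxy group, which is why a mild activator is expected to suffice and the isopropyl and methyl ethers should survive. Closure requires the aryloxy group cis to the carboxyl carbon; at the acylium stage the C2=C3 bond has partial single-bond character, so any E material should interconvert and be drawn through. The bromine on ring B is inert here and stands in for the acid-labile prenyl group.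

Step 12
Reactants: 15 3-[3-bromo-4-methoxy-5-(propan-2-yloxy)phenyl]-5,7-di(propan-2-yloxy)chromen-4-one
Product: 16 3-(3-bromo-5-hydroxy-4-methoxyphenyl)-5,7-dihydroxychromen-4-one
Conditions: BCl3, CH2Cl2, −78 °C to rt; then MeOH, H2O
Reagents that add atoms: none
Why: Lewis-acid dealkylation: BCl3 coordinates the ether oxygens and chloride removes the secondary isopropyl groups much faster than the primary methyl group, a selectivity that also holds for vicinal isopropoxy/methoxy arenes; the 5-ether, chelated to the carbonyl, goes first, and the bromide and chromone are inert.

Step 13
Reactants: 16 3-(3-bromo-5-hydroxy-4-methoxyphenyl)-5,7-dihydroxychromen-4-one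
Product: 17 3-[3-(acetyloxy)-5-bromo-4-methoxyphenyl]-4-oxo-4H-chromene-5,7-diyl diacetate
Conditions: Ac2O, pyridine, DMAP (cat.), rt
Reagents that add atoms: acetic anhydride, CC(=O)OC(C)=O
Why: Acylation of the three phenols, with DMAP for the hydrogen-bonded 5-OH; the acetates keep phenoxides out of the palladium step and are removed under conditions that do not touch the prenyl group.

Step 14
Reactants: 17 3-[3-(acetyloxy)-5-bromo-4-methoxyphenyl]-4-oxo-4H-chromene-5,7-diyl diacetate; 18 4,4,5,5-tetramethyl-2-(3-methylbut-2-enyl)-1,3,2-dioxaborolane (prenyl pinacol boronate)
Product: 20 5,7-dihydroxy-3-[3-hydroxy-4-methoxy-5-(3-methylbut-2-enyl)phenyl]chromen-4-one (target CNP0231521.0), via prenylated triacetate 19 (not isolated)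
Conditions: Pd(dppf)Cl2 (5 mol%), CsF, THF, 65 °C; then K2CO3, MeOH, rt; aq. HCl work-up
Reagents that add atoms: none
Why: Suzuki–Miyaura coupling of the aryl bromide with the fluoride-activated allylic boronate, then methanolysis of the aryl acetates in the same flask. After oxidative addition to zerovalent palladium and transmetalation, the allyl–palladium intermediate is expected to couple at its unsubstituted terminus, because bond formation at the tertiary carbon next to the ortho-methoxy aryl group is hindered.

## Compound list

1 | 5-bromovanillin (3-bromo-4-hydroxy-5-methoxybenzaldehyde) | COc1cc(C=O)cc(Br)c1O | starting material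
2 | 3-bromo-4,5-dihydroxybenzaldehyde | O=Cc1cc(O)c(O)c(Br)c1 | intermediate
3 | 3-bromo-5-hydroxy-4-methoxybenzaldehyde | COc1c(O)cc(C=O)cc1Br | intermediate
4 | 3-bromo-4-methoxy-5-(propan-2-yloxy)benzaldehyde | COc1c(OC(C)C)cc(C=O)cc1Br | intermediate
5 | 1-bromo-2-methoxy-5-[2-(methylsulfanyl)-2-(methylsulfinyl)ethenyl]-3-(propan-2-yloxy)benzene (racemic at sulfur, alkene geometry not controlled) | COc1c(OC(C)C)cc(C=C(SC)S(C)=O)cc1Br | intermediate
6 | methyl 2-[3-bromo-4-methoxy-5-(propan-2-yloxy)phenyl]acetate | COC(=O)Cc1cc(Br)c(OC)c(OC(C)C)c1 | intermediate
7 | methyl formate | COC=O | starting material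
8 | methyl (Z)-2-[3-bromo-4-methoxy-5-(propan-2-yloxy)phenyl]-3-hydroxyprop-2-enoate | O/C=C(\C(=O)OC)c1cc(Br)c(OC)c(OC(C)C)c1 | intermediate
9 | methyl (Z)-2-[3-bromo-4-methoxy-5-(propan-2-yloxy)phenyl]-3-{[(4-methylphenyl)sulfonyl]oxy}prop-2-enoate | Cc1ccc(S(=O)(=O)O/C=C(\C(=O)OC)c2cc(Br)c(OC)c(OC(C)C)c2)cc1 | intermediate
10 | phloroglucinol (benzene-1,3,5-triol) | Oc1cc(O)cc(O)c1 | starting material
11 | 3,5-di(propan-2-yloxy)phenol | CC(C)Oc1cc(O)cc(OC(C)C)c1 | intermediate
12 | methyl (Z)-2-[3-bromo-4-methoxy-5-(propan-2-yloxy)phenyl]-3-[3,5-di(propan-2-yloxy)phenoxy]prop-2-enoate | CC(C)Oc1cc(OC(C)C)cc(O/C=C(\C(=O)OC)c2cc(Br)c(OC)c(OC(C)C)c2)c1 | intermediate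
13 | (Z)-2-[3-bromo-4-methoxy-5-(propan-2-yloxy)phenyl]-3-[3,5-di(propan-2-yloxy)phenoxy]prop-2-enoic acid | CC(C)Oc1cc(OC(C)C)cc(O/C=C(\C(=O)O)c2cc(Br)c(OC)c(OC(C)C)c2)c1 | intermediate
14 | (Z)-2-[3-bromo-4-methoxy-5-(propan-2-yloxy)phenyl]-3-[3,5-di(propan-2-yloxy)phenoxy]prop-2-enoic trifluoroacetic anhydride | CC(C)Oc1cc(OC(C)C)cc(O/C=C(\C(=O)OC(=O)C(F)(F)F)c2cc(Br)c(OC)c(OC(C)C)c2)c1 | intermediate (not isolated)
15 | 3-[3-bromo-4-methoxy-5-(propan-2-yloxy)phenyl]-5,7-di(propan-2-yloxy)chromen-4-one | CC(C)Oc1cc(OC(C)C)c2c(c1)occ(-c1cc(Br)c(OC)c(OC(C)C)c1)c2=O | intermediate
16 | 3-(3-bromo-5-hydroxy-4-methoxyphenyl)-5,7-dihydroxychromen-4-one | COc1c(O)cc(-c2coc3cc(O)cc(O)c3c2=O)cc1Br | intermediate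
17 | 3-[3-(acetyloxy)-5-bromo-4-methoxyphenyl]-4-oxo-4H-chromene-5,7-diyl diacetate | COc1c(OC(C)=O)cc(-c2coc3cc(OC(C)=O)cc(OC(C)=O)c3c2=O)cc1Br | intermediate
18 | 4,4,5,5-tetramethyl-2-(3-methylbut-2-enyl)-1,3,2-dioxaborolane | CC(C)=CCB1OC(C)(C)C(C)(C)O1 | starting material
19 | 3-[3-(acetyloxy)-4-methoxy-5-(3-methylbut-2-enyl)phenyl]-4-oxo-4H-chromene-5,7-diyl diacetate | COc1c(OC(C)=O)cc(-c2coc3cc(OC(C)=O)cc(OC(C)=O)c3c2=O)cc1CC=C(C)C | intermediate (not isolated)
20 | 5,7-dihydroxy-3-[3-hydroxy-4-methoxy-5-(3-methylbut-2-enyl)phenyl]chromen-4-one | COc1c(O)cc(-c2coc3cc(O)cc(O)c3c2=O)cc1CC=C(C)C | target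

## Step count and risks

Total step count: 14. Longest linear sequence: 13 steps (steps 1–7 and 9–14, from 1); step 8 is a one-step side branch from 10.

**Step 11 (key step).** Closure may be outrun by intermolecular C-trifluoroacetylation of the electron-rich phenoxy ring. The enol ether linkage may be cleaved by adventitious water under the acidic conditions. Geometric interconversion may be too slow if the acylium character of 14 is smaller than assumed. Loss of the peri isopropyl group would be harmless. The fallback changes the order of bond formation, making C4–C4a first and closing ring C at C2; it sets out from 6 and 10 and returns at 16. The ester 6 is saponified (LiOH) to 2-[3-bromo-4-methoxy-5-(propan-2-yloxy)phenyl]acetic acid F1. F1 acylates 10 at carbon in BF3·OEt2 at 80 °C to give the deoxybenzoin 2-[3-bromo-4-methoxy-5-(propan-2-yloxy)phenyl]-1-(2,4,6-trihydroxyphenyl)ethanone F2. One-carbon insertion with DMF, BF3·OEt2 and MsCl closes ring C to 3-[3-bromo-4-methoxy-5-(propan-2-yloxy)phenyl]-5,7-dihydroxychromen-4-one F3, and BCl3 removes the remaining isopropyl group to give 16.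

**Step 14.** The allyl unit may be transferred through its substituted γ-terminus (SE2' transmetalation followed by fast reductive elimination), which would erode the α-regioselectivity. Reduction of the C–Br bond and premature loss of acetyl groups (harmless) are further possibilities. The fallback separates C–C coupling from the construction of the trisubstituted alkene; it sets out from 17 and returns at 19. Suzuki–Miyaura coupling of 17 with allylboronic acid pinacol ester (Pd(PPh3)4, CsF, THF, reflux), where no regiochemical question exists, gives 3-[3-(acetyloxy)-4-methoxy-5-(prop-2-enyl)phenyl]-4-oxo-4H-chromene-5,7-diyl diacetate F4. Cross-metathesis of F4 with 2-methylbut-2-ene (second-generation Grubbs catalyst, CH2Cl2, 40 °C) gives 19, which is deacetylated as in step 14 to 20.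

**Step 9.** The phenoxide may attack at sulfur (sulfonyl transfer, returning the enolate of 8), or react through a ring carbon, since 3,5-dialkoxyphenoxides are ambident. Erosion of alkene geometry is tolerated. The fallback replaces the sulfonate by a leaving group with no second electrophilic site; it sets out from 8 and returns at 12. Chlorination of 8 with the Vilsmeier reagent ((COCl)2, DMF, CH2Cl2) gives methyl 3-chloro-2-[3-bromo-4-methoxy-5-(propan-2-yloxy)phenyl]prop-2-enoate F5 (mixture of geometric isomers). Its chloride is displaced by 11 (K2CO3, DMF) to give 12.

**Step 8.** Alkylation is distributed statistically over three equivalent hydroxyls, and C-alkylation of the phloroglucinol anion may compete, so the step is certain to give material but may give little. The fallback changes the mechanism from phenoxide alkylation to acid-catalysed etherification; it sets out from 10 and returns at 11 without any new compound (entry F0). 10 is heated in propan-2-ol saturated with HCl. The reaction runs through the keto tautomer, cannot C-alkylate and slows sharply after the second ether.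

## Further compounds

F1 | step 11 | 2-[3-bromo-4-methoxy-5-(propan-2-yloxy)phenyl]acetic acid | COc1c(OC(C)C)cc(CC(=O)O)cc1Br
F2 | step 11 | 2-[3-bromo-4-methoxy-5-(propan-2-yloxy)phenyl]-1-(2,4,6-trihydroxyphenyl)ethanone | COc1c(OC(C)C)cc(CC(=O)c2c(O)cc(O)cc2O)cc1Br
F3 | step 11 | 3-[3-bromo-4-methoxy-5-(propan-2-yloxy)phenyl]-5,7-dihydroxychromen-4-one | COc1c(OC(C)C)cc(-c2coc3cc(O)cc(O)c3c2=O)cc1Br
F4 | step 14 | 3-[3-(acetyloxy)-4-methoxy-5-(prop-2-enyl)phenyl]-4-oxo-4H-chromene-5,7-diyl diacetate | COc1c(OC(C)=O)cc(-c2coc3cc(OC(C)=O)cc(OC(C)=O)c3c2=O)cc1CC=C
F5 | step 9 | methyl 3-chloro-2-[3-bromo-4-methoxy-5-(propan-2-yloxy)phenyl]prop-2-enoate (mixture of geometric isomers) | COC(=O)C(=CCl)c1cc(Br)c(OC)c(OC(C)C)c1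
F0 | step 8 | none | none
A1 | alternative 1 | 4-hydroxy-6-methylpyran-2-one | Cc1cc(O)cc(=O)o1
A2 | alternative 1 | 4-hydroxy-6-{3-[4-methoxy-3-(methoxymethoxy)-5-(3-methylbut-2-enyl)phenyl]-2-oxopropyl}pyran-2-one | COCOc1cc(CC(=O)Cc2cc(O)cc(=O)o2)cc(CC=C(C)C)c1OC
A3 | alternative 1 | 2-[4-methoxy-3-(methoxymethoxy)-5-(3-methylbut-2-enyl)phenyl]-1-(2,4,6-trihydroxyphenyl)ethanone | COCOc1cc(CC(=O)c2c(O)cc(O)cc2O)cc(CC=C(C)C)c1OC
A4 | alternative 2 | 1-methoxypropan-2-one | COCC(C)=O
A5 | alternative 2 | ethyl (3E)-7-methyl-2-oxoocta-3,6-dienoate | CCOC(=O)C(=O)/C=C/CC=C(C)C
A6 | alternative 2 | ethyl trans-4-methoxy-5-(3-methylbut-2-enyl)-3-oxocyclohex-1-ene-1-carboxylate (racemic) | CCOC(=O)C1=CC(=O)[C@@H](OC)[C@H](CC=C(C)C)C1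
A7 | alternative 2 | ethyl 3-hydroxy-4-methoxy-5-(3-methylbut-2-enyl)benzoate | CCOC(=O)c1cc(O)c(OC)c(CC=C(C)C)c1
A8 | alternative 3 | 3-methoxy-4-(3-methylbut-2-enyl)furan | COc1cocc1CC=C(C)C
A9 | alternative 3 | methyl prop-2-ynoate | C#CC(=O)OC
A10 | alternative 3 | methyl 3-hydroxy-4-methoxy-5-(3-methylbut-2-enyl)benzoate | COC(=O)c1cc(O)c(OC)c(CC=C(C)C)c1
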